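At constant temperature the constants stay put, while time changes what the flask holds.

substrate 1.2 M; free catalyst 2.4 mM; impurity 2.3 mM

    substrate + free catalyst ⇌ catalyst intermediate (K1 = 0.37 M⁻¹, k1 = 430 M⁻¹ s⁻¹)
    catalyst intermediate → free catalyst + target (k2 = 14 s⁻¹)
    free catalyst + impurity → spent catalyst A (k3 = 77 M⁻¹ s⁻¹)
    catalyst intermediate → spent catalyst B (k4 = 0.0089 s⁻¹)

1. the form that holds most of the catalyst when 20 % of the substrate are converted (spent catalyst B / spent catalyst A / free catalyst / catalyst intermediate)
2. its share of the catalyst then

The substrate is charged in large excess, so look at the two small charges. The impurity, at 2.3 mM, lies below the catalyst, at 2.4 mM, which makes it the limiting reagent of step 3. Each impurity takes one catalyst. So the surplus, the catalyst charge minus the impurity charge, is 0.100 mM.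

But step 4 also takes catalyst. An intermediate goes on to target at 840 min⁻¹ and to spent catalyst B at 0.53 min⁻¹. So reaching 20 % conversion, about 0.240 M of target, costs about 0.153 mM of catalyst as spent catalyst B. That is more than the surplus. In this flask, then, spent catalyst A should stop below the impurity charge. My balance puts spent catalyst A at about 93.6 % of the catalyst, less whatever still works. Free catalyst meets the charged impurity at 11 min⁻¹, against 0.53 min⁻¹ for an intermediate's loss to spent catalyst B, so I commit to spent catalyst A, a little under that estimate.

The forecast names spent catalyst A at 92.5 %, holding that the impurity “kills it over the same span in which the substrate turns over”. My reckoning gives an upper estimate, not that figure.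

In this flask, spent catalyst A holds 92.5 % at 4.94 min, as forecast. Spent catalyst B then stands at 6.35 %, or 0.152 mM, above the surplus of 0.100 mM. After 15.0 min, this flask still keeps 2.74 % of its impurity, with target at 21.3 %. In a second flask with twice the free catalyst, the surplus becomes 2.50 mM, and the rate changes by a factor of 87.4.

The constants are assumed; what happens was integrated by code.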